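## Analysis of the target

The target is a plakortolide-type peroxylactone: a 1,2-dioxane (ring A: O–O, C3, C4, C5, C6) cis-fused along C3–C4 to a γ-butyrolactone (ring B: C1, C2, C3, C4, O), with the C7–C16 chain on C6. Atoms are numbered from the lactone carbonyl C1 to the benzylic alkene carbon C16. Three stereocentres lie in the bicycle, C3 (S), C4 (S) and C6 (R): the cis fusion ties C3 to C4, the chain carbon C7 on C6 is cis to the lactone oxygen on C4, and the two methyl groups share the opposite face. The fourth, C8 (R), carries a methyl group and is insulated from C6 by the C7 methylene; the chain ends in an (E)-C11=C12 alkene and an (E)-styrene (C15=C16). Sensitive groups are the O–O bond (low-valent metals, hydrides, hydrogenation), the C3–H next to it (Kornblum–DeLaMare cleavage), the β-peroxy lactone (base-induced E1cB opening) and the styrene (radical and electrophilic oxidants). The hard problem is C6: it is fully substituted and bears the peroxide, and its two carbon substituents (CH3 and the chain CH2) are sterically alike. Every C6–O bond formation (radical capture of O2, SN1, conjugate addition) and every equilibration is therefore expected to give both epimers, and C8 is too far away to help. The feature that invites a different cut is that C6 of ring A, once the exocyclic C6–C7 bond is removed, is a methyl ketone held as a cyclic peroxyketal between the peroxide oxygen and C5. Its configuration can then be set by C–C bond formation on the flat peroxycarbenium ion, whose faces are told apart by the ring stereocentres C3 and C4 and not by CH3 versus CH2R, and both ketal epimers funnel into one product.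

## Retrosynthetic reasoning

**C11=C12 (27 ⇒ 19 + 25).** The chain is cut at the isolated E alkene by a Julia–Kocienski olefination between peroxy aldehyde 19 and sulfone 25 (through carbanion 26). This keeps the styrene and the 1,5-diene out of the ozonolysis and Lewis-acid steps and uses an E-selective, metal-free olefination as the last step. Sulfone 25 comes from 20, 21 and 23 through 22 and 24 by cross-metathesis, S-alkylation and oxidation.

**C10–C11 (19 ⇒ 15 through 18).** One carbon is added to aldehyde 15 with ylide 17 (from 16) and the enol ether 18 is hydrolysed. The detour is forced by parity: an enol-type donor that attacks through C7 can place its carbonyl only on C8, C10 or C12, and C10 is the position that activates the C8=C9 bond for the next disconnection.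

**C8–H (15 ⇒ 14).** The remote methyl stereocentre is set by conjugate reduction of the β-methyl enal 14 with an ene-reductase. No ring stereocentre can control C8, so a catalyst that distinguishes CH3 from CH2R is needed. The enzyme class does this for citral, contains nothing that reduces O–O, and avoids amine catalysts, which could form a dienamine toward C7 and expel the peroxide from C6.

**C6–C7 (14 ⇒ 10 + 12 through 13), the key cut.** The bond between the peroxy carbon and the chain is formed by addition of silyl dienol ether 12 to peroxycarbenium ion 13, generated from the methoxy peroxyketal 10. The cut is placed here because it turns the one stereocentre that C–O chemistry cannot control into a facial-selectivity problem on a cis-fused bicycle. It also makes the precursor 10 a small compound that needs no control at C6. The forward reaction must ionise only the exocyclic C–O bond, react at the terminal carbon of the donor, and add on the face cis to the lactone oxygen.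

**O–C3 and the C6 ketal (10 ⇒ 9 ⇒ 7 through 8).** Ring A is opened at O–C3 by a retro peroxy-Michael addition to the hydroperoxy ketal 9. The ketal carbon of 9 comes from the 1,1-disubstituted alkene of butenolide 7 by Criegee ozonolysis with trapping of carbonyl oxide 8 by the alcohol solvent. The forward Michael step only has to close a six-membered ring onto a butenolide, which fixes C3 from C4 through the cis fusion.

**Ring B and C4 (7 ⇒ 4 + 5 through 6; 4 ⇒ 3 ⇒ 1 + 2).** The butenolide is made from α-hydroxy aldehyde 4 and the cumulated ylide 5 (acylation to 6, then intramolecular Wittig). Aldehyde 4 comes from diol 3, and 3 from the copper-catalysed opening of epoxide 1 by Grignard reagent 2. C4, the root of all ring stereochemistry, is thus bought as a quaternary epoxide carbon and never touched.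

**Donor (12 ⇐ 11).** The dienol ether is one silylation away from enal 11.

## Alternatives that were turned down

**Alternative 1:** the textbook route. Disconnection: O–C6 and O–C3 of ring A. Forward key step: cobalt-catalysed hydroperoxysilylation (Mukaiyama–Isayama; Co(thd)2, O2, Et3SiH; thd = 2,2,6,6-tetramethylheptane-3,5-dionate) of the 1,1-disubstituted alkene of butenolide A1 to the triethylsilyl peroxide A2, then desilylation and peroxy-Michael closure. Turned down for three reasons:
- C6 is created when O2 captures a planar, acyclic tertiary radical whose CH3 and CH2R groups are the same size, so A2 should form as both C6 epimers and half of the material is lost at a late stage.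
- There is neither a kinetic nor a thermodynamic handle to correct this, because the two epimeric bicycles differ only in which of two like-sized groups is axial.
- The hydrogen-atom-transfer conditions also attack a styrene or a trisubstituted alkene, so the chain has to be masked (silyl ether in A1) and built afterwards. This costs the same end-game steps without solving C6.

**Alternative 2:** Disconnection: both C–O bonds of the peroxide at once. Forward key step: [4+2] cycloaddition of singlet oxygen to the (3E,5E)-diene acid A3 to give the 3,6-dihydro-1,2-dioxine A4, then lactonisation of the carboxyl group onto C4 of the C4=C5 alkene. The attraction is real: diene geometry translates CH3 versus CH2R into the C3/C6 relationship, and cis fusion then sets C4. Turned down because: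
- Nothing controls the diene face relative to C8, which sits behind a methylene, so two diastereomers are expected in equal amounts.
- The reactive s-cis conformer must hold the C6 methyl "inside", which is strongly disfavoured, so ene reactions at the many allylic positions and at the trisubstituted chain alkene should compete.
- The lactonisation needs either acid, which can ionise the allylic tertiary C6–O bond, or an iodolactonisation followed by radical deiodination next to the O–O bond.

**Alternative 3:** Disconnection: C6–O alone, by a stereospecific substitution. Forward key step: acid-catalysed opening of the enantioenriched 2,2-disubstituted epoxide A5 by H2O2 at the tertiary carbon with inversion, giving the β-hydroperoxy alcohol A6. This is the one reliable stereospecific entry to a tertiary hydroperoxide. Turned down because: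
- It leaves oxygen on the neighbouring carbon (C5 in A6), and both neighbours of C6 are CH2 in the target.
- The C5–OH would have to be exchanged for the C4–C5 bond next to a quaternary peroxy carbon (neopentyl substitution, or an aldehyde route that again leaves oxygen), which costs several steps with the peroxide present.
- The epoxide A5 itself comes from a 1,1-dialkyl alkene for which asymmetric epoxidation again has to distinguish CH3 from CH2R.

Key step: step 7

## Route

Step 1
Reactants: 1 (R)-2-methylglycidol; 2 isopropenylmagnesium bromide
Product: 3 (2S)-2,4-dimethylpent-4-ene-1,2-diol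
Conditions: 2 (2.5 equiv), CuI (10 mol %), THF, −30 to 0 °C; aq. NH4Cl
Reagents that add atoms: none
Why: Copper-catalysed Grignard opening of the 2,2-disubstituted epoxide at its unsubstituted CH2 (SN2); the first equivalent of 2 only deprotonates the alcohol; the quaternary carbinol (C4 of the target) is not involved, so its configuration is carried over from 1 (the descriptor changes from R to S only through the priority rules).

Step 2
Reactants: 3 (2S)-2,4-dimethylpent-4-ene-1,2-diol
Product: 4 (2S)-2-hydroxy-2,4-dimethylpent-4-enal
Conditions: (COCl)2, DMSO, CH2Cl2, −78 °C; Et3N, −78 to 0 °C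
Reagents that add atoms: none
Why: Swern oxidation; only the primary alcohol can be oxidised and C4 carries no hydrogen, so nothing can epimerise.

Step 3
Reactants: 4 (2S)-2-hydroxy-2,4-dimethylpent-4-enal; 5 (triphenylphosphoranylidene)ketene
Product: 7 (5S)-5-methyl-5-(2-methylprop-2-en-1-yl)furan-2(5H)-one, via acyl ylide 6 (not isolated)
Conditions: toluene, 80 °C
Reagents that add atoms: none
Why: The tertiary alcohol adds to the cumulated ylide 5 to give acyl ylide 6, which closes by intramolecular Wittig reaction onto the neighbouring aldehyde; the ring enforces the Z alkene of the butenolide and C4 is untouched.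

Step 4
Reactants: 7 (5S)-5-methyl-5-(2-methylprop-2-en-1-yl)furan-2(5H)-one
Product: 9 (5S)-5-(2-hydroperoxy-2-methoxypropyl)-5-methylfuran-2(5H)-one (both epimers at the ketal carbon), via carbonyl oxide 8 (not isolated)
Conditions: O3, CH2Cl2/MeOH 4:1, −78 °C, indicator end point; N2 purge; concentrate cold, short silica plug
Reagents that add atoms: ozone ([O-][O+]=O); methanol (CO)
Why: Criegee ozonolysis: the electron-rich 1,1-disubstituted alkene reacts far faster than the electron-poor butenolide alkene; cycloreversion of the primary ozonide should place the carbonyl oxide on the more substituted carbon (8) and release formaldehyde, and methanol traps 8 as the methoxy hydroperoxide; the ketal centre (C6) forms as both epimers, which is harmless because step 7 erases it.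

Step 5
Reactants: 9 (5S)-5-(2-hydroperoxy-2-methoxypropyl)-5-methylfuran-2(5H)-one
Product: 10 (4aS,7aS)-3-methoxy-3,4a-dimethyltetrahydro-3H-furo[3,2-c][1,2]dioxin-6(4H)-one (both epimers at ring position 3, which is C6 of the target)
Conditions: Et2NH (0.3 equiv), CF3CH2OH, 23 °C
Reagents that add atoms: none
Why: Intramolecular peroxy-Michael addition (6-exo-trig) of the hydroperoxide to the butenolide under amine catalysis in a protic fluorinated solvent, which protonates the enolate before it can attack the O–O bond; the tether on C4 can reach C3 only from its own face, so ring B becomes cis-fused and C3 (S) is set by C4.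

Step 6
Reactants: 11 3-methylbut-2-enal
Product: 12 tert-butyl(dimethyl){[(1E)-3-methylbuta-1,3-dien-1-yl]oxy}silane
Conditions: TBSOTf, Et3N, Et2O, 0 to 23 °C
Reagents that add atoms: tert-butyldimethylsilyl trifluoromethanesulfonate (CC(C)(C)[Si](C)(C)OS(=O)(=O)C(F)(F)F)
Why: O-silylation of the enal followed by γ-deprotonation by the amine gives the (E)-silyl dienol ether, a standard vinylogous Mukaiyama donor.

Step 7
Reactants: 10 (4aS,7aS)-3-methoxy-3,4a-dimethyltetrahydro-3H-furo[3,2-c][1,2]dioxin-6(4H)-one (both C6 epimers); 12 tert-butyl(dimethyl){[(1E)-3-methylbuta-1,3-dien-1-yl]oxy}silane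
Product: 14 (2E)-4-[(3R,4aS,7aS)-3,4a-dimethyl-6-oxohexahydro-3H-furo[3,2-c][1,2]dioxin-3-yl]-3-methylbut-2-enal, via peroxycarbenium ion 13 (not isolated)
Conditions: TiCl4 (1.2 equiv), CH2Cl2, −78 °C; 12 (2 equiv), −78 to −40 °C; aq. NaHCO3
Reagents that add atoms: none
Why: TiCl4 removes methoxide from either C6 epimer of 10 and both give the same peroxycarbenium ion 13, so the step is stereoconvergent; the closest known reaction type is the Lewis-acid substitution of cyclic alkoxy peroxyketals (3-alkoxy-1,2-dioxolanes and 1,2-dioxanes) by allylsilanes, silyl enol ethers and silyl ketene acetals, run here with a silyl dienol ether as vinylogous Mukaiyama donor. No ring is closed in this step (ring A was closed 6-exo-trig in step 5); the step forms the C6–C7 bond, joins the chain to the bicycle and creates the quaternary peroxy carbon. Ion 13 should react through the half-chair in which the lactone oxygen on C4 is pseudoaxial and the C4 methyl and the C3–C2 bond are pseudoequatorial, the arrangement favoured both sterically and electrostatically. The donor attacks through its terminal CH2 (the γ-carbon, favoured over α-attack by the hindered tertiary cation) along the axial trajectory that leads directly to a chair, that is on the face cis to the lactone oxygen and trans to the C4 methyl. The new C6 centre (R) is therefore controlled by C3 and C4 of the ring and not by the size difference between CH3 and CH2R, which is the reason for making this bond last. The selectivities needed are ionisation of the exocyclic C6–OMe bond and not of the ring C6–O or the O–O bond (low temperature, methoxide as the better ligand for titanium), γ- over α-attack, and the facial choice secured by the cis-fused bicycle. Loss of the silyl group to chloride gives enal 14, expected mainly as the 2E isomer, which is the one carried on.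

Step 8
Reactants: 14 (2E)-4-[(3R,4aS,7aS)-3,4a-dimethyl-6-oxohexahydro-3H-furo[3,2-c][1,2]dioxin-3-yl]-3-methylbut-2-enal
Product: 15 (3S)-4-[(3R,4aS,7aS)-3,4a-dimethyl-6-oxohexahydro-3H-furo[3,2-c][1,2]dioxin-3-yl]-3-methylbutanal
Conditions: ene-reductase (Old Yellow Enzyme family; a panel member that reduces geranial to (S)-citronellal), NADP+ (cat.), D-glucose, glucose dehydrogenase, phosphate buffer pH 7, 10% DMSO, 30 °C
Reagents that add atoms: none
Why: Flavin-dependent ene-reductases deliver hydride from the reduced flavin to the β-carbon (C8) and a proton to C9 of β-methyl enals (the citral to citronellal reaction); the pocket that separates CH3 from the homoprenyl chain of citral should separate CH3 from the CH2-bicycle here, so C8 is set by the enzyme (S in 15, which is 8R in the target); no reagent able to reduce O–O and no amine that could trigger loss of the peroxide from C6 is present.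

Step 9
Reactants: 15 (3S)-4-[(3R,4aS,7aS)-3,4a-dimethyl-6-oxohexahydro-3H-furo[3,2-c][1,2]dioxin-3-yl]-3-methylbutanal; 16 (methoxymethyl)triphenylphosphonium chloride
Product: 18 (3R,4aS,7aS)-3-[(2R)-5-methoxy-2-methylpent-4-en-1-yl]-3,4a-dimethyltetrahydro-3H-furo[3,2-c][1,2]dioxin-6(4H)-one (E/Z mixture), via phosphorus ylide 17 (not isolated)
Conditions: 16, KN(SiMe3)2, THF, 0 °C; then 15, −78 to 0 °C
Reagents that add atoms: none
Why: Wittig reaction of the non-stabilised ylide 17 with an unhindered aldehyde; the ylide is preformed and the aldehyde added at −78 °C so that carbonyl addition outruns deprotonation at C2 (E1cB opening of ring A, which is in any case reversible); the enol ether geometry is irrelevant and C8 is not enolisable.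

Step 10
Reactants: 18 (3R,4aS,7aS)-3-[(2R)-5-methoxy-2-methylpent-4-en-1-yl]-3,4a-dimethyltetrahydro-3H-furo[3,2-c][1,2]dioxin-6(4H)-one
Product: 19 (4R)-5-[(3R,4aS,7aS)-3,4a-dimethyl-6-oxohexahydro-3H-furo[3,2-c][1,2]dioxin-3-yl]-4-methylpentanal
Conditions: 1 M aq. HCl, THF, 23 °C
Reagents that add atoms: water (O)
Why: Acid hydrolysis of the enol ether gives the aldehyde one carbon longer; the dialkyl peroxide, the lactone and the C8 centre tolerate dilute acid.

Step 11
Reactants: 20 5-bromopent-1-ene; 21 styrene
Product: 22 [(1E)-5-bromopent-1-en-1-yl]benzene
Conditions: second-generation Grubbs catalyst (2 mol %), 21 (3 equiv), CH2Cl2, 40 °C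
Reagents that add atoms: none
Why: Olefin cross-metathesis driven by loss of ethene; styrene partners give the E alkene under thermodynamic control.

Step 12
Reactants: 22 [(1E)-5-bromopent-1-en-1-yl]benzene; 23 1-phenyl-1H-tetrazole-5-thiol
Product: 24 1-phenyl-5-{[(4E)-5-phenylpent-4-en-1-yl]sulfanyl}-1H-tetrazole
Conditions: K2CO3, DMF, 23 °C
Reagents that add atoms: none
Why: SN2 S-alkylation of the thiolate by the primary bromide.

Step 13
Reactants: 24 1-phenyl-5-{[(4E)-5-phenylpent-4-en-1-yl]sulfanyl}-1H-tetrazole
Product: 25 1-phenyl-5-{[(4E)-5-phenylpent-4-en-1-yl]sulfonyl}-1H-tetrazole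
Conditions: (NH4)6Mo7O24·4H2O (10 mol %), 30% aq. H2O2, EtOH, 0 to 23 °C
Reagents that add atoms: hydrogen peroxide (OO)
Why: Molybdate-catalysed oxidation of the sulfide to the sulfone; under these conditions the conjugated alkene is not epoxidised.

Step 14
Reactants: 19 (4R)-5-[(3R,4aS,7aS)-3,4a-dimethyl-6-oxohexahydro-3H-furo[3,2-c][1,2]dioxin-3-yl]-4-methylpentanal; 25 1-phenyl-5-{[(4E)-5-phenylpent-4-en-1-yl]sulfonyl}-1H-tetrazole
Product: 27 (3R,4aS,7aS)-3,4a-dimethyl-3-[(2R,5E,9E)-2-methyl-10-phenyldeca-5,9-dien-1-yl]tetrahydro-3H-furo[3,2-c][1,2]dioxin-6(4H)-one, via potassium sulfonyl carbanion 26 (not isolated)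
Conditions: 25, KN(SiMe3)2, DME, −60 °C; then 19, −60 to 23 °C; aq. NH4Cl
Reagents that add atoms: none
Why: Julia–Kocienski olefination: addition of carbanion 26 to the aldehyde, Smiles rearrangement and elimination of SO2 and the tetrazolone; with potassium in DME an unbranched aldehyde should give the (E)-C11=C12 alkene; 26 is preformed so that no free amide base meets the β-peroxy lactone, and no stereocentre is touched.

## Compound list

1 | (R)-2-methylglycidol, [(2R)-2-methyloxiran-2-yl]methanol | C[C@@]1(CO)CO1 | starting material
2 | isopropenylmagnesium bromide, bromo(prop-1-en-2-yl)magnesium | CC(=C)[Mg]Br | starting material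
3 | (2S)-2,4-dimethylpent-4-ene-1,2-diol | C=C(C)C[C@](C)(O)CO | intermediate
4 | (2S)-2-hydroxy-2,4-dimethylpent-4-enal | C=C(C)C[C@](C)(O)C=O | intermediate
5 | (triphenylphosphoranylidene)ketene | O=C=C=P(c1ccccc1)(c1ccccc1)c1ccccc1 | starting material
6 | (2S)-2,4-dimethyl-1-oxopent-4-en-2-yl (triphenylphosphoranylidene)acetate (acyl ylide) | C=C(C)C[C@@](C)(C=O)OC(=O)C=P(c1ccccc1)(c1ccccc1)c1ccccc1 | intermediate (not isolated)
7 | (5S)-5-methyl-5-(2-methylprop-2-en-1-yl)furan-2(5H)-one | C=C(C)C[C@@]1(C)C=CC(=O)O1 | intermediate
8 | carbonyl oxide of (5S)-5-methyl-5-(2-oxopropyl)furan-2(5H)-one | CC(=[O+][O-])C[C@@]1(C)C=CC(=O)O1 | intermediate (not isolated)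
9 | (5S)-5-(2-hydroperoxy-2-methoxypropyl)-5-methylfuran-2(5H)-one (both epimers at the ketal carbon) | COC(C)(OO)C[C@@]1(C)C=CC(=O)O1 | intermediate
10 | (4aS,7aS)-3-methoxy-3,4a-dimethyltetrahydro-3H-furo[3,2-c][1,2]dioxin-6(4H)-one (both epimers at position 3) | COC1(C)C[C@]2(C)OC(=O)C[C@@H]2OO1 | intermediate
11 | 3-methylbut-2-enal | CC(C)=CC=O | starting material
12 | tert-butyl(dimethyl){[(1E)-3-methylbuta-1,3-dien-1-yl]oxy}silane | C=C(C)/C=C/O[Si](C)(C)C(C)(C)C | intermediate
13 | (4aS,7aS)-3,4a-dimethyl-6-oxo-4,4a,7,7a-tetrahydro-6H-furo[3,2-c][1,2]dioxin-2-ium (peroxycarbenium ion) | CC=1C[C@]2(C)OC(=O)C[C@@H]2O[O+]=1 | intermediate (not isolated)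
14 | (2E)-4-[(3R,4aS,7aS)-3,4a-dimethyl-6-oxohexahydro-3H-furo[3,2-c][1,2]dioxin-3-yl]-3-methylbut-2-enal | O=C/C=C(\C)C[C@]1(C)C[C@]2(C)OC(=O)C[C@@H]2OO1 | intermediate
15 | (3S)-4-[(3R,4aS,7aS)-3,4a-dimethyl-6-oxohexahydro-3H-furo[3,2-c][1,2]dioxin-3-yl]-3-methylbutanal | O=CC[C@@H](C)C[C@]1(C)C[C@]2(C)OC(=O)C[C@@H]2OO1 | intermediate
16 | (methoxymethyl)triphenylphosphonium chloride | COC[P+](c1ccccc1)(c1ccccc1)c1ccccc1.[Cl-] | starting material
17 | (methoxymethylidene)triphenylphosphorane | COC=P(c1ccccc1)(c1ccccc1)c1ccccc1 | intermediate (not isolated)
18 | (3R,4aS,7aS)-3-[(2R)-5-methoxy-2-methylpent-4-en-1-yl]-3,4a-dimethyltetrahydro-3H-furo[3,2-c][1,2]dioxin-6(4H)-one (E isomer drawn, E/Z mixture) | CO/C=C/C[C@@H](C)C[C@]1(C)C[C@]2(C)OC(=O)C[C@@H]2OO1 | intermediate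
19 | (4R)-5-[(3R,4aS,7aS)-3,4a-dimethyl-6-oxohexahydro-3H-furo[3,2-c][1,2]dioxin-3-yl]-4-methylpentanal | O=CCC[C@@H](C)C[C@]1(C)C[C@]2(C)OC(=O)C[C@@H]2OO1 | intermediate
20 | 5-bromopent-1-ene | C=CCCCBr | starting material
21 | styrene | C=Cc1ccccc1 | starting material
22 | [(1E)-5-bromopent-1-en-1-yl]benzene | BrCCC/C=C/c1ccccc1 | intermediate
23 | 1-phenyl-1H-tetrazole-5-thiol | Sc1nnnn1-c1ccccc1 | starting material
24 | 1-phenyl-5-{[(4E)-5-phenylpent-4-en-1-yl]sulfanyl}-1H-tetrazole | S(CCC/C=C/c1ccccc1)c1nnnn1-c1ccccc1 | intermediate
25 | 1-phenyl-5-{[(4E)-5-phenylpent-4-en-1-yl]sulfonyl}-1H-tetrazole | O=S(=O)(CCC/C=C/c1ccccc1)c1nnnn1-c1ccccc1 | intermediate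
26 | potassium salt of the α-sulfonyl carbanion of 25 | [K+].O=S(=O)([CH-]CC/C=C/c1ccccc1)c1nnnn1-c1ccccc1 | intermediate (not isolated)
27 | (3R,4aS,7aS)-3,4a-dimethyl-3-[(2R,5E,9E)-2-methyl-10-phenyldeca-5,9-dien-1-yl]tetrahydro-3H-furo[3,2-c][1,2]dioxin-6(4H)-one | C[C@H](CC/C=C/CC/C=C/c1ccccc1)C[C@]1(C)C[C@]2(C)OC(=O)C[C@@H]2OO1 | target

## Step count and least certain steps

Total step count: 14. Longest linear sequence: 10 steps (steps 1 to 5, 7 to 10 and 14).

**Step 7 (key step).** Most likely to go wrong: ionisation on the wrong side of the peroxyketal or heterolysis of the O–O bond with a 1,2-shift (Hock/Criegee-type fragmentation), proton loss from C5 of the cation, or attack through the α-carbon and acid-induced oligomerisation of the labile dienol ether. The cation is tertiary and the donor is more sensitive than the allylsilanes for which this chemistry is best known. Fallback, from 10 back to 14: substitution of 10 with 2-methylallyltrimethylsilane and TiCl4 or SnCl4 (Hosomi–Sakurai-type substitution of a peroxyketal, the best-precedented member of the class, with the same facial argument) should give (3R,4aS,7aS)-3,4a-dimethyl-3-(2-methylprop-2-en-1-yl)tetrahydro-3H-furo[3,2-c][1,2]dioxin-6(4H)-one F1. Cross-metathesis of F1 with (E)-but-2-enal (second-generation Hoveyda–Grubbs catalyst, CH2Cl2, 40 °C) would then build the C8=C9 bond and deliver 14 for step 8.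

**Step 8.** Most likely to go wrong: poor acceptance or slow turnover of the bulky, poorly soluble substrate, or an opposite stereochemical reading of residual 2Z isomer. The bicycle sits two atoms from the reacting carbon and many ene-reductases convert E and Z enals to opposite enantiomers. Fallback, from 14 back to 15 without new compounds: replace biocatalysis by counter-anion-directed iminium catalysis (morpholinium salt of the chiral phosphoric acid TRIP, the enantiomer that gives (S)-citronellal from citral, with a Hantzsch ester in dioxane). This is convergent for E/Z mixtures. Its own hazard, the reason it is not the first choice, is dienamine formation toward C7 followed by expulsion of the peroxide from C6.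

**Step 4.** Most likely to go wrong: partition of the primary ozonide toward formaldehyde O-oxide and the ketone, or attack of excess ozone on the butenolide alkene. The preference for the more substituted carbonyl oxide is a tendency, not a rule. Fallback, from 7 back to 9: ozonolysis with reductive work-up (dimethyl sulfide) gives (5S)-5-methyl-5-(2-oxopropyl)furan-2(5H)-one F2. Perketalisation of F2 with the urea adduct of H2O2 and catalytic Sc(OTf)3 in methanol would then form 9 from the ketone instead of from the carbonyl oxide.

**Step 5.** Most likely to go wrong: loss of H2O2 or methanol from the hydroperoxy ketal before ring closure, or nucleophilic epoxidation of the butenolide (Weitz–Scheffer pathway) when the enolate attacks the O–O bond. Fallback, from 7 back to 14: ketone F2 (made as above) is treated with the urea adduct of H2O2 and catalytic Et2NH in CF3CH2OH. Reversible hemiketal formation and peroxy-Michael closure should then collect the material under thermodynamic control as the cyclic peroxyhemiketal (4aS,7aS)-3-hydroxy-3,4a-dimethyltetrahydro-3H-furo[3,2-c][1,2]dioxin-6(4H)-one F3. Acetylation (Ac2O, pyridine) gives (4aS,7aS)-3,4a-dimethyl-6-oxohexahydro-3H-furo[3,2-c][1,2]dioxin-3-yl acetate F4, which enters step 7 in place of 10 and gives 14 through the same cation 13.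

**Step 14.** Most likely to go wrong: deprotonation at C2 by the sulfonyl carbanion with E1cB opening of ring A, base-induced cleavage at C3–H, or incomplete E selectivity, all on the most valuable intermediate. Fallback, from 19 back to 27: Wittig methylenation of 19 with methylidenetriphenylphosphorane (tolerance of phosphorus ylides having been shown in step 9) gives (3R,4aS,7aS)-3,4a-dimethyl-3-[(2R)-2-methylhex-5-en-1-yl]tetrahydro-3H-furo[3,2-c][1,2]dioxin-6(4H)-one F5. Base-free cross-metathesis of F5 with [(1E)-hexa-1,5-dien-1-yl]benzene F6 (from hexa-1,5-diene and 21 by cross-metathesis) using the second-generation Grubbs catalyst would give 27. The price is an E/Z mixture at C11=C12 that has to be separated, and some competing metathesis at the styrene.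

## Further compounds

F1 | step 7 | (3R,4aS,7aS)-3,4a-dimethyl-3-(2-methylprop-2-en-1-yl)tetrahydro-3H-furo[3,2-c][1,2]dioxin-6(4H)-one | C=C(C)C[C@]1(C)C[C@]2(C)OC(=O)C[C@@H]2OO1
F0 | step 8 | none | none
F2 | step 4 | (5S)-5-methyl-5-(2-oxopropyl)furan-2(5H)-one | CC(=O)C[C@@]1(C)C=CC(=O)O1
F3 | step 5 | (4aS,7aS)-3-hydroxy-3,4a-dimethyltetrahydro-3H-furo[3,2-c][1,2]dioxin-6(4H)-one (both epimers at position 3) | OC1(C)C[C@]2(C)OC(=O)C[C@@H]2OO1
F4 | step 5 | (4aS,7aS)-3,4a-dimethyl-6-oxohexahydro-3H-furo[3,2-c][1,2]dioxin-3-yl acetate (both epimers at position 3) | CC(=O)OC1(C)C[C@]2(C)OC(=O)C[C@@H]2OO1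
F5 | step 14 | (3R,4aS,7aS)-3,4a-dimethyl-3-[(2R)-2-methylhex-5-en-1-yl]tetrahydro-3H-furo[3,2-c][1,2]dioxin-6(4H)-one | C=CCC[C@@H](C)C[C@]1(C)C[C@]2(C)OC(=O)C[C@@H]2OO1
F6 | step 14 | [(1E)-hexa-1,5-dien-1-yl]benzene | C=CCC/C=C/c1ccccc1
A1 | alternative 1 | (5S)-5-[(4R)-7-{[tert-butyl(dimethyl)silyl]oxy}-4-methyl-2-methylideneheptyl]-5-methylfuran-2(5H)-one | CC(C)(C)[Si](C)(C)OCCC[C@@H](C)CC(=C)C[C@@]1(C)C=CC(=O)O1
A2 | alternative 1 | (5S)-5-[(4R)-7-{[tert-butyl(dimethyl)silyl]oxy}-2,4-dimethyl-2-[(triethylsilyl)peroxy]heptyl]-5-methylfuran-2(5H)-one (both epimers at the peroxy carbon) | CC(C)(C)[Si](C)(C)OCCC[C@@H](C)CC(C)(OO[Si](CC)(CC)CC)C[C@@]1(C)C=CC(=O)O1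
A3 | alternative 2 | (3E,5E,8R)-4,6,8,12-tetramethyltrideca-3,5,11-trienoic acid | OC(=O)C/C=C(\C)/C=C(\C)C[C@H](C)CCC=C(C)C
A4 | alternative 2 | 2-{(3S,6R)-6-[(2R)-2,6-dimethylhept-5-en-1-yl]-4,6-dimethyl-3,6-dihydro-1,2-dioxin-3-yl}acetic acid | CC(C)=CCC[C@@H](C)C[C@]1(C)C=C(C)[C@H](CC(O)=O)OO1
A5 | alternative 3 | (2S)-2-[(2R)-2,6-dimethylhept-5-en-1-yl]-2-methyloxirane | C[C@]1(C[C@H](C)CCC=C(C)C)CO1
A6 | alternative 3 | (2R,4R)-2-hydroperoxy-2,4,8-trimethylnon-7-en-1-ol | OC[C@](C)(OO)C[C@H](C)CCC=C(C)C
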